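**Retrosynthetic overview**
1. Target 42 ⇐ desilylation of 41 ⇐ ring-closing metathesis at C2=C3 (ten-membered ring, closed last) of acyclic triene 40.
2. 40 ⇐ Yamaguchi esterification of the C8 alcohol (after Mitsunobu inversion) with (2S,3S)-epoxyangelic acid 34 ⇐ adduct 36.
3. Key C7–C8 bond: Zn-mediated Barbier allylation of aldehyde 30 (fragment B) with bromomethylbutenolide 19 (fragment A); this unveils the α-methylene lactone and sets C7.
4. Fragment A: C6 from (S)-but-3-ene-1,2-diol, oxirane by Sharpless epoxidation, butenolide by acrylate ring-closing metathesis.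
5. Fragment B: C9 by Noyori hydrogenation, (E)-dienoate by aldol/E1cB. Ring order: oxirane → lactone → ten-membered carbocycle.

Assumption: germacrane numbering is used for atom labels (ring C1–C10, lactone C11/C12 with exo-methylene C13, ester carbon C14), and (S)-but-3-ene-1,2-diol and angelic acid are taken as purchasable.

**Route**

Step 1
Reactants: 1 (2S)-but-3-ene-1,2-diol
Product: 2 (3S)-3,4-bis[(tert-butyldimethylsilyl)oxy]but-1-ene
Conditions: TBSCl (2.3 equiv), imidazole, DMF, 0 °C to rt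
Reagents that add atoms: tert-butyldimethylsilyl chloride, CC(C)(C)[Si](C)(C)Cl
Why: Silyl ether formation on both hydroxyls; the C6 stereocentre comes from the chiral pool and is not touched.

Step 2
Reactants: 2 (3S)-3,4-bis[(tert-butyldimethylsilyl)oxy]but-1-ene
Product: 3 (2S)-2-[(tert-butyldimethylsilyl)oxy]but-3-en-1-ol
Conditions: HF·pyridine, pyridine, THF, 0 °C
Reagents that add atoms: none
Why: Selective desilylation, the unhindered primary silyl ether being cleaved much faster than the secondary allylic one under buffered HF.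

Step 3
Reactants: 3 (2S)-2-[(tert-butyldimethylsilyl)oxy]but-3-en-1-ol; 4 ethyl 2-(triphenyl-λ5-phosphanylidene)propanoate
Product: 6 ethyl (2E,4S)-4-[(tert-butyldimethylsilyl)oxy]-2-methylhexa-2,5-dienoate, via aldehyde 5 (not isolated)
Conditions: Dess–Martin periodinane, CH2Cl2, 0 °C to rt; then 4 (2.5 equiv), rt to 40 °C, one pot
Reagents that add atoms: none
Why: Dess–Martin oxidation followed in the same flask by a Wittig reaction with the stabilised α-branched ylide gives the (E)-trisubstituted enoate, and trapping the α-silyloxy aldehyde at once avoids its racemisation.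

Step 4
Reactants: 6 ethyl (2E,4S)-4-[(tert-butyldimethylsilyl)oxy]-2-methylhexa-2,5-dienoate
Product: 7 (2E,4S)-4-[(tert-butyldimethylsilyl)oxy]-2-methylhexa-2,5-dien-1-ol
Conditions: iBu2AlH (2.2 equiv), CH2Cl2, −78 °C; aqueous work-up
Reagents that add atoms: none
Why: Ester-to-allylic-alcohol hydride reduction proceeds 1,2 at −78 °C without touching the alkenes or the silyl ether.

Step 5
Reactants: 7 (2E,4S)-4-[(tert-butyldimethylsilyl)oxy]-2-methylhexa-2,5-dien-1-ol
Product: 8 [(2R,3R)-3-{(1S)-1-[(tert-butyldimethylsilyl)oxy]prop-2-en-1-yl}-2-methyloxiran-2-yl]methanol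
Conditions: Ti(OiPr)4 (10 mol%), D-(−)-diethyl tartrate (12 mol%), tBuOOH, 4 Å molecular sieves, CH2Cl2, −20 °C
Reagents that add atoms: tert-butyl hydroperoxide, CC(C)(C)OO
Why: Sharpless asymmetric epoxidation, in which the D-(−)-tartrate catalyst delivers oxygen to the face that gives the (2R,3R)-epoxide (C4 and C5) under reagent control while the non-allylic vinyl group is inert.

Step 6
Reactants: 8 [(2R,3R)-3-{(1S)-1-[(tert-butyldimethylsilyl)oxy]prop-2-en-1-yl}-2-methyloxiran-2-yl]methanol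
Product: 9 (2S,3R)-3-{(1S)-1-[(tert-butyldimethylsilyl)oxy]prop-2-en-1-yl}-2-methyloxirane-2-carbaldehyde
Conditions: Dess–Martin periodinane, pyridine, CH2Cl2, 0 °C
Reagents that add atoms: none
Why: Dess–Martin oxidation to the epoxy aldehyde, which has no α-hydrogen and therefore cannot epimerise (the C4 label changes by CIP priority only).

Step 7
Reactants: 9 (2S,3R)-3-{(1S)-1-[(tert-butyldimethylsilyl)oxy]prop-2-en-1-yl}-2-methyloxirane-2-carbaldehyde
Product: 10 tert-butyl({(1S)-1-[(2R,3R)-3-ethenyl-3-methyloxiran-2-yl]prop-2-en-1-yl}oxy)dimethylsilane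
Conditions: Ph3PCH3Br, KN(SiMe3)2, THF, −78 to 0 °C
Reagents that add atoms: methyltriphenylphosphonium bromide, C[P+](c1ccccc1)(c1ccccc1)c1ccccc1.[Br-]
Why: Wittig methylenation converts the aldehyde into the C3 vinyl group needed for the final ring closure.

Step 8
Reactants: 10 tert-butyl({(1S)-1-[(2R,3R)-3-ethenyl-3-methyloxiran-2-yl]prop-2-en-1-yl}oxy)dimethylsilane
Product: 11 (1S)-1-[(2R,3R)-3-ethenyl-3-methyloxiran-2-yl]prop-2-en-1-ol
Conditions: Bu4NF, AcOH, THF, 0 °C to rt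
Reagents that add atoms: none
Why: Fluoride desilylation, buffered with acetic acid so that the liberated epoxy alkoxide does not undergo Payne rearrangement.

Step 9
Reactants: 12 ethyl 2-(bromomethyl)prop-2-enoate; 13 (4-methoxyphenyl)methanol
Product: 14 ethyl 2-{[(4-methoxyphenyl)methoxy]methyl}prop-2-enoate
Conditions: NaH, THF, 0 °C
Reagents that add atoms: none
Why: Williamson-type etherification, the alkoxide displacing the allylic bromide (direct and SN2′ attack give the same ether).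

Step 10
Reactants: 14 ethyl 2-{[(4-methoxyphenyl)methoxy]methyl}prop-2-enoate
Product: 15 2-{[(4-methoxyphenyl)methoxy]methyl}prop-2-enoic acid
Conditions: LiOH, THF/H2O, 0 °C to rt; then 1 M HCl to pH 3
Reagents that add atoms: lithium hydroxide, [Li+].[OH-]
Why: Saponification of the ethyl ester followed by acidification gives the acrylic acid partner.

Step 11
Reactants: 11 (1S)-1-[(2R,3R)-3-ethenyl-3-methyloxiran-2-yl]prop-2-en-1-ol; 15 2-{[(4-methoxyphenyl)methoxy]methyl}prop-2-enoic acid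
Product: 16 (1S)-1-[(2R,3R)-3-ethenyl-3-methyloxiran-2-yl]prop-2-en-1-yl 2-{[(4-methoxyphenyl)methoxy]methyl}prop-2-enoate
Conditions: DCC, DMAP (cat.), CH2Cl2, 0 °C to rt
Reagents that add atoms: none
Why: Steglich esterification acylates the C6 hydroxyl with retention of configuration.

Step 12
Reactants: 16 (1S)-1-[(2R,3R)-3-ethenyl-3-methyloxiran-2-yl]prop-2-en-1-yl 2-{[(4-methoxyphenyl)methoxy]methyl}prop-2-enoate
Product: 17 (5S)-5-[(2R,3R)-3-ethenyl-3-methyloxiran-2-yl]-3-{[(4-methoxyphenyl)methoxy]methyl}furan-2(5H)-one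
Conditions: second-generation Grubbs catalyst RuCl2(=CHPh)(PCy3)(H2IMes) (5 mol%), CH2Cl2 (5 mM), reflux
Reagents that add atoms: none
Why: Ring-closing metathesis between the acrylate and the neighbouring vinyl group closes the five-membered butenolide, the vinyl group on the quaternary epoxide carbon being too hindered and geometrically unable to compete.

Step 13
Reactants: 17 (5S)-5-[(2R,3R)-3-ethenyl-3-methyloxiran-2-yl]-3-{[(4-methoxyphenyl)methoxy]methyl}furan-2(5H)-one
Product: 18 (5S)-5-[(2R,3R)-3-ethenyl-3-methyloxiran-2-yl]-3-(hydroxymethyl)furan-2(5H)-one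
Conditions: DDQ, CH2Cl2/pH 7 phosphate buffer, 0 °C to rt
Reagents that add atoms: none
Why: Oxidative cleavage of the 4-methoxybenzyl ether under neutral conditions spares the vinyl epoxide and the base-sensitive butenolide.

Step 14
Reactants: 18 (5S)-5-[(2R,3R)-3-ethenyl-3-methyloxiran-2-yl]-3-(hydroxymethyl)furan-2(5H)-one
Product: 19 (5S)-3-(bromomethyl)-5-[(2R,3R)-3-ethenyl-3-methyloxiran-2-yl]furan-2(5H)-one
Conditions: CBr4, PPh3, CH2Cl2, 0 °C
Reagents that add atoms: carbon tetrabromide, BrC(Br)(Br)Br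
Why: Appel bromination gives the allylic bromide (fragment A) under neutral conditions.

Step 15
Reactants: 20 methyl 4-chloro-3-oxobutanoate; 13 (4-methoxyphenyl)methanol
Product: 21 methyl 4-[(4-methoxyphenyl)methoxy]-3-oxobutanoate
Conditions: NaH (2.2 equiv), THF, 0 °C to rt; then AcOH
Reagents that add atoms: none
Why: Williamson etherification on the sodium enolate of the chloro keto ester (the enolate shields the ketone) installs the protected C8 oxygen.

Step 16
Reactants: 21 methyl 4-[(4-methoxyphenyl)methoxy]-3-oxobutanoate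
Product: 22 methyl (3S)-3-hydroxy-4-[(4-methoxyphenyl)methoxy]butanoate
Conditions: RuCl2[(R)-BINAP] (0.5 mol%), H2 (50 atm), MeOH, 50 °C
Reagents that add atoms: none
Why: Noyori asymmetric hydrogenation of the β-keto ester, in which the (R)-BINAP catalyst reduces the ester-chelated ketone from one face to set C9 as 3S (the sense known for 4-alkoxy- and 4-chloro-3-oxobutanoates).

Step 17
Reactants: 22 methyl (3S)-3-hydroxy-4-[(4-methoxyphenyl)methoxy]butanoate
Product: 23 methyl (3S)-4-[(4-methoxyphenyl)methoxy]-3-[(triethylsilyl)oxy]butanoate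
Conditions: Et3SiCl, imidazole, CH2Cl2, 0 °C
Reagents that add atoms: chlorotriethylsilane, CC[Si](Cl)(CC)CC
Why: Silyl ether protection of the C9 hydroxyl with a group that does not chelate in the later allylation and can be removed last.

Step 18
Reactants: 23 methyl (3S)-4-[(4-methoxyphenyl)methoxy]-3-[(triethylsilyl)oxy]butanoate; 24 prop-2-enal
Product: 26 methyl 3-hydroxy-2-{(1S)-2-[(4-methoxyphenyl)methoxy]-1-[(triethylsilyl)oxy]ethyl}pent-4-enoate, via lithium enolate 25 (not isolated)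
Conditions: LiN(iPr)2, THF, −78 °C; then 24, −78 °C; AcOH quench
Reagents that add atoms: none
Why: Kinetic ester enolate formation and aldol 1,2-addition to acrolein at −78 °C (β-silyloxide loss suppressed by temperature), the two new stereocentres being erased in the next step.

Step 19
Reactants: 26 methyl 3-hydroxy-2-{(1S)-2-[(4-methoxyphenyl)methoxy]-1-[(triethylsilyl)oxy]ethyl}pent-4-enoate
Product: 28 methyl (2E)-2-{(1S)-2-[(4-methoxyphenyl)methoxy]-1-[(triethylsilyl)oxy]ethyl}penta-2,4-dienoate, via acetate 27 (not isolated)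
Conditions: Ac2O, Et3N, DMAP (cat.), CH2Cl2, 0 °C; then DBU, rt
Reagents that add atoms: none
Why: Acetylation and E1cB elimination give the conjugated dienoate with the vinyl group trans to the ester (the thermodynamically favoured 2E geometry) without affecting C9, whose hydrogen is not acidified by the ester.

Step 20
Reactants: 28 methyl (2E)-2-{(1S)-2-[(4-methoxyphenyl)methoxy]-1-[(triethylsilyl)oxy]ethyl}penta-2,4-dienoate
Product: 29 methyl (2E)-2-{(1S)-2-hydroxy-1-[(triethylsilyl)oxy]ethyl}penta-2,4-dienoate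
Conditions: DDQ, CH2Cl2/pH 7 phosphate buffer, 0 °C
Reagents that add atoms: none
Why: Oxidative 4-methoxybenzyl ether cleavage is neutral, so the triethylsilyl ether survives and the electron-poor diene is inert.

Step 21
Reactants: 29 methyl (2E)-2-{(1S)-2-hydroxy-1-[(triethylsilyl)oxy]ethyl}penta-2,4-dienoate
Product: 30 methyl (2E)-2-{(1S)-2-oxo-1-[(triethylsilyl)oxy]ethyl}penta-2,4-dienoate
Conditions: Dess–Martin periodinane, pyridine, CH2Cl2, 0 °C; used at once
Reagents that add atoms: none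
Why: Dess–Martin oxidation under pyridine buffering gives the configurationally labile α-silyloxy aldehyde (fragment B) without enolisation.

Step 22
Reactants: 31 (2Z)-2-methylbut-2-enoic acid
Product: 32 (2Z)-2-methylbut-2-en-1-ol
Conditions: LiAlH4, Et2O, 0 °C
Reagents that add atoms: none
Why: Hydride reduction of the acid to the allylic alcohol with retention of the Z geometry.

Step 23
Reactants: 32 (2Z)-2-methylbut-2-en-1-ol
Product: 33 [(2R,3S)-2,3-dimethyloxiran-2-yl]methanol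
Conditions: Ti(OiPr)4 (10 mol%), D-(−)-diethyl tartrate (12 mol%), tBuOOH, 4 Å molecular sieves, CH2Cl2, −20 °C
Reagents that add atoms: tert-butyl hydroperoxide, CC(C)(C)OO
Why: Sharpless asymmetric epoxidation with D-(−)-tartrate gives the (2R,3S)-epoxy alcohol, the cis relationship of the hydroxymethyl and C3-methyl groups following from the Z alkene.

Step 24
Reactants: 33 [(2R,3S)-2,3-dimethyloxiran-2-yl]methanol
Product: 34 (2S,3S)-2,3-dimethyloxirane-2-carboxylic acid
Conditions: TEMPO (cat.), (diacetoxyiodo)benzene (2.2 equiv), MeCN/H2O, rt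
Reagents that add atoms: water, O
Why: Oxoammonium oxidation of the primary alcohol through the aldehyde hydrate gives the acid without touching the epoxide (the C2 label becomes S by CIP priority only).

Step 25
Reactants: 19 (5S)-3-(bromomethyl)-5-[(2R,3R)-3-ethenyl-3-methyloxiran-2-yl]furan-2(5H)-one; 30 methyl (2E)-2-{(1S)-2-oxo-1-[(triethylsilyl)oxy]ethyl}penta-2,4-dienoate
Product: 36 methyl (2E)-2-[(1S,2R)-2-{(2S,3R)-2-[(2R,3R)-3-ethenyl-3-methyloxiran-2-yl]-4-methylidene-5-oxooxolan-3-yl}-2-hydroxy-1-[(triethylsilyl)oxy]ethyl]penta-2,4-dienoate, via allylzinc bromide 35 (not isolated)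
Conditions: Zn dust, THF/sat. aq. NH4Cl (2:1), 0 °C to rt
Reagents that add atoms: none
Why: Barbier-type carbonyl allylation in which the allylzinc reacts through its γ-carbon in a chair Zimmerman–Traxler transition state, anti to the C6 substituent (sets C7, trans lactone) with allylic transposition to the exo-methylene lactone, giving the 7,8-anti adduct with C8 as R, a sense reinforced by Felkin–Anh addition to the α-silyloxy aldehyde.

Step 26
Reactants: 36 methyl (2E)-2-[(1S,2R)-2-{(2S,3R)-2-[(2R,3R)-3-ethenyl-3-methyloxiran-2-yl]-4-methylidene-5-oxooxolan-3-yl}-2-hydroxy-1-[(triethylsilyl)oxy]ethyl]penta-2,4-dienoate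
Product: 37 methyl (2E)-2-[(1S,2S)-2-{(2S,3R)-2-[(2R,3R)-3-ethenyl-3-methyloxiran-2-yl]-4-methylidene-5-oxooxolan-3-yl}-2-(formyloxy)-1-[(triethylsilyl)oxy]ethyl]penta-2,4-dienoate
Conditions: PPh3, DIAD (premixed), HCO2H, THF, 0 °C to rt
Reagents that add atoms: formic acid, O=CO
Why: Mitsunobu reaction with the small, acidic formic acid inverts C8 by SN2 displacement to the 8S configuration of the target.

Step 27
Reactants: 37 methyl (2E)-2-[(1S,2S)-2-{(2S,3R)-2-[(2R,3R)-3-ethenyl-3-methyloxiran-2-yl]-4-methylidene-5-oxooxolan-3-yl}-2-(formyloxy)-1-[(triethylsilyl)oxy]ethyl]penta-2,4-dienoate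
Product: 38 methyl (2E)-2-[(1S,2S)-2-{(2S,3R)-2-[(2R,3R)-3-ethenyl-3-methyloxiran-2-yl]-4-methylidene-5-oxooxolan-3-yl}-2-hydroxy-1-[(triethylsilyl)oxy]ethyl]penta-2,4-dienoate
Conditions: KHCO3 (cat.), MeOH, 0 °C
Reagents that add atoms: none
Why: Chemoselective methanolysis of the formate, which is far more labile than the lactone, the methyl ester or the silyl ether, with retention at C8.

Step 28
Reactants: 38 methyl (2E)-2-[(1S,2S)-2-{(2S,3R)-2-[(2R,3R)-3-ethenyl-3-methyloxiran-2-yl]-4-methylidene-5-oxooxolan-3-yl}-2-hydroxy-1-[(triethylsilyl)oxy]ethyl]penta-2,4-dienoate; 34 (2S,3S)-2,3-dimethyloxirane-2-carboxylic acid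
Product: 40 methyl (2E)-2-[(1S,2S)-2-{(2S,3S)-2-[(2R,3R)-3-ethenyl-3-methyloxiran-2-yl]-4-methylidene-5-oxooxolan-3-yl}-2-{[(2S,3S)-2,3-dimethyloxirane-2-carbonyl]oxy}-1-[(triethylsilyl)oxy]ethyl]penta-2,4-dienoate, via mixed anhydride 39 (not isolated)
Conditions: 34, 2,4,6-trichlorobenzoyl chloride, Et3N, THF, rt; then 38, DMAP, toluene, rt
Reagents that add atoms: none
Why: Yamaguchi esterification via the mixed anhydride acylates the hindered C8 alcohol with retention and without opening either epoxide (the C7 label becomes S by CIP priority only).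

Step 29
Reactants: 40 methyl (2E)-2-[(1S,2S)-2-{(2S,3S)-2-[(2R,3R)-3-ethenyl-3-methyloxiran-2-yl]-4-methylidene-5-oxooxolan-3-yl}-2-{[(2S,3S)-2,3-dimethyloxirane-2-carbonyl]oxy}-1-[(triethylsilyl)oxy]ethyl]penta-2,4-dienoate
Product: 41 9-O-triethylsilyl ether of 42, methyl (1(10)E,2Z,4R,5R,6S,7S,8S,9S)-8-{[(2S,3S)-2,3-dimethyloxirane-2-carbonyl]oxy}-4,5-epoxy-12-oxo-9-[(triethylsilyl)oxy]-6,12-epoxygermacra-1(10),2,11(13)-trien-14-oate
Conditions: second-generation Grubbs catalyst RuCl2(=CHPh)(PCy3)(H2IMes) (15 mol%), toluene (1 mM), 80 °C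
Reagents that add atoms: none
Why: Ring-closing metathesis of the two terminal alkenes closes the ten-membered ring, whose size and cis C1=C10 enoate enforce the cis (Z) C2=C3 alkene, while the trisubstituted enoate and the exo-methylene lactone are inert.

Step 30
Reactants: 41 9-O-triethylsilyl ether of 42
Product: 42 methyl (1(10)E,2Z,4R,5R,6S,7R,8S,9S)-8-{[(2S,3S)-2,3-dimethyloxirane-2-carbonyl]oxy}-4,5-epoxy-9-hydroxy-12-oxo-6,12-epoxygermacra-1(10),2,11(13)-trien-14-oate (CNP0131597.1)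
Conditions: HF·pyridine, pyridine, THF, 0 °C
Reagents that add atoms: none
Why: Buffered fluoride cleavage of the triethylsilyl ether frees the C9 hydroxyl without acid opening of the vinyl epoxide or acyl migration.

**Compound list**

1 | (2S)-but-3-ene-1,2-diol | OC[C@@H](O)C=C | starting material
2 | (3S)-3,4-bis[(tert-butyldimethylsilyl)oxy]but-1-ene | CC(C)(C)[Si](C)(C)OC[C@@H](O[Si](C)(C)C(C)(C)C)C=C | intermediate
3 | (2S)-2-[(tert-butyldimethylsilyl)oxy]but-3-en-1-ol | OC[C@@H](O[Si](C)(C)C(C)(C)C)C=C | intermediate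
4 | ethyl 2-(triphenyl-λ5-phosphanylidene)propanoate | CCOC(=O)C(C)=P(c1ccccc1)(c1ccccc1)c1ccccc1 | starting material
5 | (2S)-2-[(tert-butyldimethylsilyl)oxy]but-3-enal | O=C[C@@H](O[Si](C)(C)C(C)(C)C)C=C | intermediate
6 | ethyl (2E,4S)-4-[(tert-butyldimethylsilyl)oxy]-2-methylhexa-2,5-dienoate | CCOC(=O)/C(C)=C/[C@@H](O[Si](C)(C)C(C)(C)C)C=C | intermediate
7 | (2E,4S)-4-[(tert-butyldimethylsilyl)oxy]-2-methylhexa-2,5-dien-1-ol | OC/C(C)=C/[C@@H](O[Si](C)(C)C(C)(C)C)C=C | intermediate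
8 | [(2R,3R)-3-{(1S)-1-[(tert-butyldimethylsilyl)oxy]prop-2-en-1-yl}-2-methyloxiran-2-yl]methanol | C=C[C@H](O[Si](C)(C)C(C)(C)C)[C@H]1O[C@]1(C)CO | intermediate
9 | (2S,3R)-3-{(1S)-1-[(tert-butyldimethylsilyl)oxy]prop-2-en-1-yl}-2-methyloxirane-2-carbaldehyde | C=C[C@H](O[Si](C)(C)C(C)(C)C)[C@H]1O[C@]1(C)C=O | intermediate
10 | tert-butyl({(1S)-1-[(2R,3R)-3-ethenyl-3-methyloxiran-2-yl]prop-2-en-1-yl}oxy)dimethylsilane | C=C[C@H](O[Si](C)(C)C(C)(C)C)[C@H]1O[C@]1(C)C=C | intermediate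
11 | (1S)-1-[(2R,3R)-3-ethenyl-3-methyloxiran-2-yl]prop-2-en-1-ol | C=C[C@H](O)[C@H]1O[C@]1(C)C=C | intermediate
12 | ethyl 2-(bromomethyl)prop-2-enoate | C=C(CBr)C(=O)OCC | starting material
13 | (4-methoxyphenyl)methanol | COc1ccc(CO)cc1 | starting material
14 | ethyl 2-{[(4-methoxyphenyl)methoxy]methyl}prop-2-enoate | C=C(COCc1ccc(OC)cc1)C(=O)OCC | intermediate
15 | 2-{[(4-methoxyphenyl)methoxy]methyl}prop-2-enoic acid | C=C(COCc1ccc(OC)cc1)C(=O)O | intermediate
16 | (1S)-1-[(2R,3R)-3-ethenyl-3-methyloxiran-2-yl]prop-2-en-1-yl 2-{[(4-methoxyphenyl)methoxy]methyl}prop-2-enoate | C=C[C@H](OC(=O)C(=C)COCc1ccc(OC)cc1)[C@H]1O[C@]1(C)C=C | intermediate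
17 | (5S)-5-[(2R,3R)-3-ethenyl-3-methyloxiran-2-yl]-3-{[(4-methoxyphenyl)methoxy]methyl}furan-2(5H)-one | COc1ccc(COCC2=C[C@@H]([C@H]3O[C@]3(C)C=C)OC2=O)cc1 | intermediate
18 | (5S)-5-[(2R,3R)-3-ethenyl-3-methyloxiran-2-yl]-3-(hydroxymethyl)furan-2(5H)-one | OCC1=C[C@@H]([C@H]2O[C@]2(C)C=C)OC1=O | intermediate
19 | (5S)-3-(bromomethyl)-5-[(2R,3R)-3-ethenyl-3-methyloxiran-2-yl]furan-2(5H)-one | BrCC1=C[C@@H]([C@H]2O[C@]2(C)C=C)OC1=O | intermediate
20 | methyl 4-chloro-3-oxobutanoate | COC(=O)CC(=O)CCl | starting material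
21 | methyl 4-[(4-methoxyphenyl)methoxy]-3-oxobutanoate | COC(=O)CC(=O)COCc1ccc(OC)cc1 | intermediate
22 | methyl (3S)-3-hydroxy-4-[(4-methoxyphenyl)methoxy]butanoate | COC(=O)C[C@H](O)COCc1ccc(OC)cc1 | intermediate
23 | methyl (3S)-4-[(4-methoxyphenyl)methoxy]-3-[(triethylsilyl)oxy]butanoate | COC(=O)C[C@H](O[Si](CC)(CC)CC)COCc1ccc(OC)cc1 | intermediate
24 | prop-2-enal (acrolein) | C=CC=O | starting material
25 | lithium (3S)-1-methoxy-4-[(4-methoxyphenyl)methoxy]-3-[(triethylsilyl)oxy]but-1-en-1-olate (lithium enolate of 23) | [Li]OC(OC)=C[C@H](O[Si](CC)(CC)CC)COCc1ccc(OC)cc1 | intermediate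
26 | methyl 3-hydroxy-2-{(1S)-2-[(4-methoxyphenyl)methoxy]-1-[(triethylsilyl)oxy]ethyl}pent-4-enoate (mixture at C2 and C3) | COC(=O)C(C(O)C=C)[C@H](O[Si](CC)(CC)CC)COCc1ccc(OC)cc1 | intermediate
27 | methyl 3-(acetyloxy)-2-{(1S)-2-[(4-methoxyphenyl)methoxy]-1-[(triethylsilyl)oxy]ethyl}pent-4-enoate (mixture at C2 and C3) | COC(=O)C(C(OC(C)=O)C=C)[C@H](O[Si](CC)(CC)CC)COCc1ccc(OC)cc1 | intermediate
28 | methyl (2E)-2-{(1S)-2-[(4-methoxyphenyl)methoxy]-1-[(triethylsilyl)oxy]ethyl}penta-2,4-dienoate | COC(=O)/C(=C/C=C)[C@H](O[Si](CC)(CC)CC)COCc1ccc(OC)cc1 | intermediate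
29 | methyl (2E)-2-{(1S)-2-hydroxy-1-[(triethylsilyl)oxy]ethyl}penta-2,4-dienoate | COC(=O)/C(=C/C=C)[C@H](O[Si](CC)(CC)CC)CO | intermediate
30 | methyl (2E)-2-{(1S)-2-oxo-1-[(triethylsilyl)oxy]ethyl}penta-2,4-dienoate | COC(=O)/C(=C/C=C)[C@H](O[Si](CC)(CC)CC)C=O | intermediate
31 | (2Z)-2-methylbut-2-enoic acid (angelic acid) | C/C=C(/C)C(=O)O | starting material
32 | (2Z)-2-methylbut-2-en-1-ol | C/C=C(/C)CO | intermediate
33 | [(2R,3S)-2,3-dimethyloxiran-2-yl]methanol | OC[C@@]1(C)O[C@H]1C | intermediate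
34 | (2S,3S)-2,3-dimethyloxirane-2-carboxylic acid | OC(=O)[C@@]1(C)O[C@H]1C | intermediate
35 | bromo{[(5S)-5-[(2R,3R)-3-ethenyl-3-methyloxiran-2-yl]-2-oxo-2,5-dihydrofuran-3-yl]methyl}zinc (allylzinc bromide from 19) | Br[Zn]CC1=C[C@@H]([C@H]2O[C@]2(C)C=C)OC1=O | intermediate
36 | methyl (2E)-2-[(1S,2R)-2-{(2S,3R)-2-[(2R,3R)-3-ethenyl-3-methyloxiran-2-yl]-4-methylidene-5-oxooxolan-3-yl}-2-hydroxy-1-[(triethylsilyl)oxy]ethyl]penta-2,4-dienoate | C=C1C(=O)O[C@H]([C@H]2O[C@]2(C)C=C)[C@H]1[C@@H](O)[C@@H](O[Si](CC)(CC)CC)/C(C(=O)OC)=C\C=C | intermediate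
37 | methyl (2E)-2-[(1S,2S)-2-{(2S,3R)-2-[(2R,3R)-3-ethenyl-3-methyloxiran-2-yl]-4-methylidene-5-oxooxolan-3-yl}-2-(formyloxy)-1-[(triethylsilyl)oxy]ethyl]penta-2,4-dienoate | C=C1C(=O)O[C@H]([C@H]2O[C@]2(C)C=C)[C@H]1[C@H](OC=O)[C@@H](O[Si](CC)(CC)CC)/C(C(=O)OC)=C\C=C | intermediate
38 | methyl (2E)-2-[(1S,2S)-2-{(2S,3R)-2-[(2R,3R)-3-ethenyl-3-methyloxiran-2-yl]-4-methylidene-5-oxooxolan-3-yl}-2-hydroxy-1-[(triethylsilyl)oxy]ethyl]penta-2,4-dienoate | C=C1C(=O)O[C@H]([C@H]2O[C@]2(C)C=C)[C@H]1[C@H](O)[C@@H](O[Si](CC)(CC)CC)/C(C(=O)OC)=C\C=C | intermediate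
39 | (2S,3S)-2,3-dimethyloxirane-2-carboxylic 2,4,6-trichlorobenzoic anhydride | O=C(OC(=O)c1c(Cl)cc(Cl)cc1Cl)[C@@]1(C)O[C@H]1C | intermediate
40 | methyl (2E)-2-[(1S,2S)-2-{(2S,3S)-2-[(2R,3R)-3-ethenyl-3-methyloxiran-2-yl]-4-methylidene-5-oxooxolan-3-yl}-2-{[(2S,3S)-2,3-dimethyloxirane-2-carbonyl]oxy}-1-[(triethylsilyl)oxy]ethyl]penta-2,4-dienoate | C=C1C(=O)O[C@H]([C@H]2O[C@]2(C)C=C)[C@H]1[C@H](OC(=O)[C@@]1(C)O[C@H]1C)[C@@H](O[Si](CC)(CC)CC)/C(C(=O)OC)=C\C=C | intermediate
41 | 9-O-triethylsilyl ether of 42, methyl (1(10)E,2Z,4R,5R,6S,7S,8S,9S)-8-{[(2S,3S)-2,3-dimethyloxirane-2-carbonyl]oxy}-4,5-epoxy-12-oxo-9-[(triethylsilyl)oxy]-6,12-epoxygermacra-1(10),2,11(13)-trien-14-oate | C=C1C(=O)O[C@H]2[C@H]1[C@H](OC(=O)[C@@]1(C)O[C@H]1C)[C@@H](O[Si](CC)(CC)CC)/C(C(=O)OC)=C\C=C/[C@@]1(C)O[C@H]21 | intermediate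
42 | methyl (1(10)E,2Z,4R,5R,6S,7R,8S,9S)-8-{[(2S,3S)-2,3-dimethyloxirane-2-carbonyl]oxy}-4,5-epoxy-9-hydroxy-12-oxo-6,12-epoxygermacra-1(10),2,11(13)-trien-14-oate (CNP0131597.1) | C=C1C(=O)O[C@H]2[C@H]1[C@H](OC(=O)[C@@]1(C)O[C@H]1C)[C@@H](O)/C(C(=O)OC)=C\C=C/[C@@]1(C)O[C@H]21 | target

**Step count and risks**

Total step count: 30 (fragment A 12 steps, acid 15 2 steps, fragment B 7 steps, acid 34 3 steps, endgame 6 steps). Longest linear sequence: 18 steps (1 → 19 → 42; steps 1–8, 11–14, 25–30).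

Steps most likely to fail:

Step 29 (ring-closing metathesis to the ten-membered ring). The vinyl group on the quaternary epoxide carbon is hindered, the diene terminus can sequester the catalyst, and oligomers may form. The fallback sets out from 40: the silyl ether is cleaved first (HF·pyridine, pyridine, THF, 0 °C) to the free C9 carbinol methyl (2E)-2-[(1S,2S)-2-{(2S,3R)-2-[(2R,3R)-3-ethenyl-3-methyloxiran-2-yl]-4-methylidene-5-oxooxolan-3-yl}-2-{[(2S,3S)-2,3-dimethyloxirane-2-carbonyl]oxy}-1-hydroxyethyl]penta-2,4-dienoate F2. The metathesis is then run on this smaller, hydroxyl-bearing triene (same catalyst, toluene, 1 mM, 80 °C), where the bulky silyl group next to the diene is gone and the free hydroxyl can assist the ruthenium carbene. The product of this closure is 42 itself, where the route is rejoined.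

Step 26 (Mitsunobu inversion at C8). The carbinol is flanked by two branched carbons and the C7 hydrogen is allylic, so elimination or no reaction is possible. The fallback leaves the SN2 manifold and sets out from 36: oxidation with Dess–Martin periodinane/pyridine (CH2Cl2, 0 °C) gives the ketone methyl (2E)-2-[(1S)-2-{(2S,3S)-2-[(2R,3R)-3-ethenyl-3-methyloxiran-2-yl]-4-methylidene-5-oxooxolan-3-yl}-2-oxo-1-[(triethylsilyl)oxy]ethyl]penta-2,4-dienoate F1. This is reduced at once with NaBH4/CeCl3·7H2O in MeOH at −78 °C (1,2-selective, sparing the methylene lactone); Felkin–Anh hydride delivery anti to the C9 silyloxy group gives the 8,9-syn alcohol, which is 38, where the route is rejoined.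

Step 28 (acylation of the hindered 8S alcohol). The free alcohol sits next to the lactone and the silyl ether, so lactone or silyl migration can compete, and the mixed anhydride may deliver the wrong acyl group. The fallback sets out from 36 and uses a Mitsunobu esterification directly with acid 34 (PPh3, DIAD, toluene, 0 °C to rt). This inverts C8 and installs the epoxy ester in one operation, so the free 8S alcohol never exists. The route is rejoined at 40 and no compound outside the list is formed, none F0.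

**Further compounds**

F2 | step 29 | methyl (2E)-2-[(1S,2S)-2-{(2S,3R)-2-[(2R,3R)-3-ethenyl-3-methyloxiran-2-yl]-4-methylidene-5-oxooxolan-3-yl}-2-{[(2S,3S)-2,3-dimethyloxirane-2-carbonyl]oxy}-1-hydroxyethyl]penta-2,4-dienoate | C=C1C(=O)O[C@H]([C@H]2O[C@]2(C)C=C)[C@H]1[C@H](OC(=O)[C@@]1(C)O[C@H]1C)[C@@H](O)/C(C(=O)OC)=C\C=C
F1 | step 26 | methyl (2E)-2-[(1S)-2-{(2S,3S)-2-[(2R,3R)-3-ethenyl-3-methyloxiran-2-yl]-4-methylidene-5-oxooxolan-3-yl}-2-oxo-1-[(triethylsilyl)oxy]ethyl]penta-2,4-dienoate | C=C1C(=O)O[C@H]([C@H]2O[C@]2(C)C=C)[C@H]1C(=O)[C@@H](O[Si](CC)(CC)CC)/C(C(=O)OC)=C\C=C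
F0 | step 28 | none | none
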